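1. Early in the oak run ring already reads 17.0% at 0.250 d, and it ends at 22.4% at 3.00 d. We count everything as a fraction of the starting material charged.

| flask | starting material | activator | protic impurity | remark | time |
|---|---|---|---|---|---|
| oak | 20 mM | 16 mM | 4 mM | run made earlier |  |
| birch | 20 mM | 8 mM | 4 mM | run made earlier |  |
| ash | 20 mM | 32 mM | 4 mM | run made earlier |  |
| elm | 40 mM | 16 mM | 4 mM | run made earlier |  |
| north-east | 20 mM (fed, over 30 h) | 16.0 mM | 4.00 mM | all else is in the flask from the start; the feed brings no volume worth counting | 3.0 d |
| south-east | 20 mM | 16.0 mM (fed, over 30 h) | 4.00 mM | all else is in the flask from the start; the feed brings no volume worth counting | 3.0 d |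
| south | 20 mM | 16.0 mM | 4.00 mM | everything together at the start | 3.0 d |

oak run (percent of the starting material charged)

| time / d | ring / % |
|---|---|
| 0.250 | 17.0 |
| 0.500 | 19.8 |
| 1.25 | 20.1 |
| 3.00 | 22.4 |

birch run (percent of the starting material charged)

| time / h | ring / % |
|---|---|
| 10.0 | 11.8 |
| 20.0 | 11.3 |
| 30.0 | 10.0 |
| 40.0 | 11.4 |

ash run (percent of the starting material charged)

| time / h | ring / % |
|---|---|
| 5.00 | 20.1 |
| 15.0 | 24.2 |
| 30.0 | 24.6 |
| 40.0 | 23.5 |

elm run (percent of the starting material charged)

| time / h | ring / % |
|---|---|
| 10.0 | 12.2 |
| 20.0 | 12.0 |
| 30.0 | 11.7 |
| 40.0 | 8.8 |

(readings scatter by 1 percentage point)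

- which flask leads in amount of ring, in percent of the starting material charged ("all alike" within 1.5 percentage points) (north-east / south-east / south / all alike)
- how much ring is there at the end, in percent of the starting material charged: north-east
- how much ring is there at the end, in percent of the starting material charged: south-east
- how much ring is there at the end, in percent of the starting material charged: south

- percentages count the starting material that a species holds: one open dimer counts as two
- ring is meant together with its idle adduct
- candidate steps: starting material + activator -> activated form; activated form -> ring; starting material + activated form -> open dimer; activated form -> decomposed reagent; activator + ring <-> idle adduct; starting material + protic impurity -> quenched substrate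

2. In oak, activator stands at a fraction 0.800. Protic impurity can take at most 0.200, which leaves at least 0.800 of the starting material. We call the lesser of these two the usable fraction, the fraction of the limiting reagent. Ring divided by usable fraction is the ring share, 0.280 in oak, and one reading carries a scatter of 0.0125 in it.

3. Birch and elm read close to this. Averaged over its readings, birch gives 0.278 and elm, with twice the starting material, gives 0.279. Ash, with activator in excess, gives 0.301 over its last three readings, which stands 0.0210 above oak, more than the scatter of one reading. The three new flasks have oak's charges, so we keep oak's share for them.

4. Now turn the question round: what would let one flask lead by 1.5 percentage points? Feeding can change how much the impurity takes, but the fraction left stays at 0.800 or above, and that is no lower than the activator fraction 0.800. So the usable fraction stays put, and a lead would need the shares of two flasks to part by 0.0187. With one reading's scatter of 0.0125 in the share, the readings do not rule out a gap of that size. Our reckoning is still 22.4% for each flask, with no leader.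

5. The forecast said all alike, with 22.5%, 20.8% and 21.3% for north-east, south-east and south, and held that “Slow feeding gives no real gain”.

    starting material + activator → activated form (k = 69.0 L mol⁻¹ h⁻¹)
    activated form → ring (k = 0.120 h⁻¹)
    starting material + activated form → open dimer (k = 1.30 L mol⁻¹ h⁻¹)
    activated form → decomposed reagent (k = 0.300 h⁻¹)
    activator + ring ⇌ idle adduct, settled at all times (K = 22.0 L mol⁻¹)
    starting material + protic impurity → quenched substrate (k = 150 L mol⁻¹ h⁻¹)

The flasks give 22.3% in north-east, 21.6% in south-east and 22.1% in south, so all alike, with north-east 0.70 points above south-east. At 3.00 d open dimer holds 0.525% in north-east and 3.30% in south-east. The ring shares come to 0.278 and 0.270, against our 0.280. Take north-east with 9.6 mM of activator: the usable fraction falls to 0.480, and the share 0.280 gives 13.4%. That flask ended with 13.6% of ring.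

The numbers in the tables were generated by integration for substances that don't exist; the scatter is artificial.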